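**Retrosynthetic overview**

1. Target 32 ⇒ 30: the C12–O acetate bond is made last, by acetate displacement on the allylic chloride obtained by ene chlorination of the propenyl group.
2. 30 ⇒ 29 ⇒ 25: the oxirane comes from Sharpless epoxidation of the C15 allylic alcohol (C–O bonds set C4 and C5); the C9–O senecioate comes from a stereoconvergent acylation of both C9 epimers (new); the C14–O ester comes from selective acylation with aldol-derived acid 24.
3. 25 ⇒ 16 ⇒ 15: the ten-membered carbocycle is closed at C9–C10 by a Nozaki–Hiyama–Kishi reaction.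
4. 15 ⇒ 10 ⇒ 5: C1=C10 by a bromo Still–Gennari olefination; C2–C3 and the C4=C5 geometry by Claisen rearrangement; C4–C5 by alkenyllithium addition.
5. 5 ⇒ 1 + 2: C7 by rhodium-catalysed asymmetric conjugate addition. Ring order: carbocycle (step 10), then oxirane (step 17).

Assumption: locants C1–C15 follow germacrane numbering of the target (C7 carries the C11–C13 propenyl unit, C9 the senecioate, C10 the C14 ester carbon, C4 the C15 hydroxymethyl; the oxirane spans C4–C5).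

**Route**

Step 1
Reactants: 1 5,6-dihydro-2H-pyran-2-one; 2 4,4,5,5-tetramethyl-2-(prop-1-en-2-yl)-1,3,2-dioxaborolane
Product: 3 (4R)-4-(prop-1-en-2-yl)oxan-2-one
Conditions: [Rh(cod)Cl]2 (1.5 mol%), (R)-BINAP (3.3 mol%), KOH (10 mol%), dioxane/H2O 10:1, 60 °C
Reagents that add atoms: none
Why: Hayashi–Miyaura rhodium-catalysed asymmetric 1,4-addition, in which the (R)-BINAP–alkenylrhodium species adds to one enantioface of the unsaturated lactone and so sets C7 (4R in 3; (S)-BINAP gives the S series with cyclic enones and this lactone).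

Step 2
Reactants: 3 (4R)-4-(prop-1-en-2-yl)oxan-2-one
Product: 4 (3R)-5-hydroxy-N-methoxy-N-methyl-3-(prop-1-en-2-yl)pentanamide
Conditions: MeNHOMe·HCl, i-PrMgCl, THF, −20 °C; aq NH4Cl
Reagents that add atoms: N,O-dimethylhydroxylamine hydrochloride, CNOC.Cl
Why: Weinreb aminolysis of the lactone by the chloromagnesium amide stores C9 as an amide that later gives the aldehyde and frees the C5 alcohol, leaving C7 untouched.

Step 3
Reactants: 4 (3R)-5-hydroxy-N-methoxy-N-methyl-3-(prop-1-en-2-yl)pentanamide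
Product: 5 (3R)-N-methoxy-N-methyl-5-oxo-3-(prop-1-en-2-yl)pentanamide
Conditions: TEMPO (10 mol%), PhI(OAc)2, CH2Cl2, 23 °C
Reagents that add atoms: none
Why: TEMPO/PhI(OAc)2 oxidation takes the primary alcohol cleanly to the aldehyde without touching the amide or the alkene, and the crude hydroxy amide is used at once so it cannot relactonise.

Step 4
Reactants: 5 (3R)-N-methoxy-N-methyl-5-oxo-3-(prop-1-en-2-yl)pentanamide; 6 tert-butyl[(2-bromoprop-2-en-1-yl)oxy]dimethylsilane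
Product: 8 (3R,5RS)-6-({[tert-butyl(dimethyl)silyl]oxy}methyl)-5-hydroxy-N-methoxy-N-methyl-3-(prop-1-en-2-yl)hept-6-enamide, via alkenyllithium 7 (not isolated)
Conditions: 6, t-BuLi (2 equiv), Et2O, −78 °C; then 5 (inverse addition), −78 °C; AcOH, −78 °C
Reagents that add atoms: none
Why: Bromine–lithium exchange followed by 1,2-addition, the aldehyde reacting much faster than the Weinreb amide at −78 °C; this brings in C3, C4 and the already protected C15 oxygen, and the new carbinol centre is left uncontrolled because the next step destroys it.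

Step 5
Reactants: 8 (3R,5RS)-6-({[tert-butyl(dimethyl)silyl]oxy}methyl)-5-hydroxy-N-methoxy-N-methyl-3-(prop-1-en-2-yl)hept-6-enamide
Product: 10 (3R,5Z)-6-({[tert-butyl(dimethyl)silyl]oxy}methyl)-N-methoxy-N-methyl-9-oxo-3-(prop-1-en-2-yl)non-5-enamide, via allyl vinyl ether 9 (not isolated)
Conditions: Hg(OAc)2 (0.3 equiv), ethyl vinyl ether, 35 °C; concentrate; PhMe, 130 °C (sealed tube)
Reagents that add atoms: ethyl vinyl ether, C=COCC
Why: Transvinylation then Claisen rearrangement through a chair transition state with the chain equatorial forms C2–C3 and the trisubstituted C4=C5 alkene with C6 cis to the CH2OSi group (5Z by CIP, i.e. C3 and C6 trans as in the ring), and delivers the C1 aldehyde without any hydride step.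

Step 6
Reactants: 11 methyl 2-[bis(2,2,2-trifluoroethoxy)phosphoryl]acetate
Product: 12 methyl 2-[bis(2,2,2-trifluoroethoxy)phosphoryl]-2,2-dibromoacetate
Conditions: Br2, NaOH, H2O, 0 °C
Reagents that add atoms: bromine, BrBr
Why: Hypobromite bromination of the doubly activated methylene runs cleanly to the dibromide, which avoids the mixtures obtained on direct monobromination.

Step 7
Reactants: 12 methyl 2-[bis(2,2,2-trifluoroethoxy)phosphoryl]-2,2-dibromoacetate
Product: 13 methyl 2-[bis(2,2,2-trifluoroethoxy)phosphoryl]-2-bromoacetate (racemic)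
Conditions: SnCl2·2H2O, EtOH/H2O, 0 °C
Reagents that add atoms: none
Why: Selective reductive mono-debromination of the gem-dibromide by SnCl2 stops at the monobromo phosphonate because the second C–Br bond is much harder to reduce.

Step 8
Reactants: 10 (3R,5Z)-6-({[tert-butyl(dimethyl)silyl]oxy}methyl)-N-methoxy-N-methyl-9-oxo-3-(prop-1-en-2-yl)non-5-enamide; 13 methyl 2-[bis(2,2,2-trifluoroethoxy)phosphoryl]-2-bromoacetate
Product: 14 methyl (2E,6Z,9R)-2-bromo-6-({[tert-butyl(dimethyl)silyl]oxy}methyl)-11-[methoxy(methyl)amino]-11-oxo-9-(prop-1-en-2-yl)undeca-2,6-dienoate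
Conditions: 13, KN(SiMe3)2, 18-crown-6, THF, −78 °C; then 10
Reagents that add atoms: none
Why: Still–Gennari-type Horner–Wadsworth–Emmons olefination, in which the trifluoroethyl phosphonate under dissociating conditions eliminates under kinetic control to the E-α-bromoacrylate (Br trans to the chain, ester cis), fixing the later C1=C10 geometry.

Step 9
Reactants: 14 methyl (2E,6Z,9R)-2-bromo-6-({[tert-butyl(dimethyl)silyl]oxy}methyl)-11-[methoxy(methyl)amino]-11-oxo-9-(prop-1-en-2-yl)undeca-2,6-dienoate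
Product: 15 (3R,5Z,9E)-10-bromo-6-({[tert-butyl(dimethyl)silyl]oxy}methyl)-11-hydroxy-3-(prop-1-en-2-yl)undeca-5,9-dienal
Conditions: i-Bu2AlH (4.5 equiv), CH2Cl2, −78 °C; aq KNaC4H4O6, 23 °C
Reagents that add atoms: none
Why: One hydride operation reduces the bromoacrylate ester to the C14 allylic alcohol and the Weinreb amide (through its stable aluminium chelate) to the C9 aldehyde, so C14–OH and C15–OSi are differentiated without protecting-group steps.

Step 10
Reactants: 15 (3R,5Z,9E)-10-bromo-6-({[tert-butyl(dimethyl)silyl]oxy}methyl)-11-hydroxy-3-(prop-1-en-2-yl)undeca-5,9-dienal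
Product: 16 (1RS,2E,6Z,9R)-6-({[tert-butyl(dimethyl)silyl]oxy}methyl)-2-(hydroxymethyl)-9-(prop-1-en-2-yl)cyclodeca-2,6-dien-1-ol
Conditions: CrCl2 (10 equiv), NiCl2 (2 mol%), DMSO/THF, 25 °C, 2 mM, slow addition
Reagents that add atoms: none
Why: Nozaki–Hiyama–Kishi reaction, in which zerovalent nickel inserts into the C–Br bond and transmetalation to trivalent chromium gives an alkenylchromium that adds only to the aldehyde with retention of alkene geometry, closing the ten-membered ring at C9–C10; C9 forms as an epimer mixture that step 15 converges.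

Step 11
Reactants: 17 (4R)-4-benzyl-3-propanoyl-1,3-oxazolidin-2-one; 18 acetaldehyde
Product: 21 (4R)-4-benzyl-3-[(2R,3S)-3-hydroxy-2-methylbutanoyl]-1,3-oxazolidin-2-one, via dibutylboron enolate 19 (not isolated), via boron aldolate 20 (not isolated)
Conditions: n-Bu2BOTf, i-Pr2NEt, CH2Cl2, 0 °C; 18, −78 to 0 °C; H2O2, MeOH, pH 7 buffer, 0 °C
Reagents that add atoms: none
Why: Evans syn aldol, in which the Z-boron enolate reacts through a Zimmerman–Traxler chair on the face opposite the benzyl group, so the (R)-auxiliary sets the (2R,3S) syn pair of the side chain.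

Step 12
Reactants: 21 (4R)-4-benzyl-3-[(2R,3S)-3-hydroxy-2-methylbutanoyl]-1,3-oxazolidin-2-one
Product: 22 (4R)-4-benzyl-3-[(2R,3S)-3-{[tert-butyl(dimethyl)silyl]oxy}-2-methylbutanoyl]-1,3-oxazolidin-2-one
Conditions: TBSOTf, 2,6-lutidine, CH2Cl2, 0 °C
Reagents that add atoms: tert-butyldimethylsilyl trifluoromethanesulfonate, CC(C)(C)[Si](C)(C)OS(=O)(=O)C(F)(F)F
Why: Silylation masks the secondary hydroxyl, which would otherwise compete in the two later acylations and invite retro-aldol cleavage.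

Step 13
Reactants: 22 (4R)-4-benzyl-3-[(2R,3S)-3-{[tert-butyl(dimethyl)silyl]oxy}-2-methylbutanoyl]-1,3-oxazolidin-2-one
Product: 24 (2R,3S)-3-{[tert-butyl(dimethyl)silyl]oxy}-2-methylbutanoic acid, via peroxy acid 23 (not isolated)
Conditions: LiOH, H2O2, THF/H2O 3:1, 0 °C; aq Na2SO3; HCl to pH 3
Reagents that add atoms: hydrogen peroxide, OO
Why: Hydroperoxide attacks the exocyclic imide carbonyl selectively, so the auxiliary is released without epimerising C2 and sulfite reduction of the peroxy acid gives the acid.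

Step 14
Reactants: 16 (1RS,2E,6Z,9R)-6-({[tert-butyl(dimethyl)silyl]oxy}methyl)-2-(hydroxymethyl)-9-(prop-1-en-2-yl)cyclodeca-2,6-dien-1-ol; 24 (2R,3S)-3-{[tert-butyl(dimethyl)silyl]oxy}-2-methylbutanoic acid
Product: 25 [(1E,5Z,8R,10RS)-5-({[tert-butyl(dimethyl)silyl]oxy}methyl)-10-hydroxy-8-(prop-1-en-2-yl)cyclodeca-1,5-dien-1-yl]methyl (2R,3S)-3-{[tert-butyl(dimethyl)silyl]oxy}-2-methylbutanoate
Conditions: DCC, DMAP (10 mol%), CH2Cl2, −20 °C
Reagents that add atoms: none
Why: Steglich esterification, in which the primary allylic C14–OH reacts far faster than the hindered secondary C9–OH at −20 °C, so the C14–O ester bond forms selectively.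

Step 15
Reactants: 25 [(1E,5Z,8R,10RS)-5-({[tert-butyl(dimethyl)silyl]oxy}methyl)-10-hydroxy-8-(prop-1-en-2-yl)cyclodeca-1,5-dien-1-yl]methyl (2R,3S)-3-{[tert-butyl(dimethyl)silyl]oxy}-2-methylbutanoate; 26 3-methylbut-2-enoic acid
Product: 28 [(1E,5Z,8R,10R)-5-({[tert-butyl(dimethyl)silyl]oxy}methyl)-10-[(3-methylbut-2-enoyl)oxy]-8-(prop-1-en-2-yl)cyclodeca-1,5-dien-1-yl]methyl (2R,3S)-3-{[tert-butyl(dimethyl)silyl]oxy}-2-methylbutanoate, via acyl carbonate 27 (not isolated)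
Conditions: 26, i-PrOCOCl, i-Pr2NEt, PhMe, 0 °C, filter; then 25, (η5-C5Ph5)Ru(CO)2Cl (5 mol%), KOt-Bu (5 mol%), (R)-benzotetramisole (10 mol%), PhMe/t-AmOH, 25 °C
Reagents that add atoms: none
Why: Proposed new method: diastereoconvergent dynamic kinetic acylation, in which the ruthenium alkoxide of 25 epimerises C9 by reversible β-hydride elimination and re-addition through the ruthenium-bound enone while the chiral isothiourea transfers the senecioyl group from acyl carbonate 27 only to the 9R carbinol (alkenyl C10 as the π-recognised large group, CH2-8 as the small one), so both ring-closure epimers funnel into the 9R ester with CO2 and isopropanol as by-products; the closest known reaction type is non-enzymatic dynamic kinetic resolution of secondary benzylic and allylic alcohols by ruthenium racemisation combined with chiral nucleophile-catalysed acyl transfer from acyl carbonates (and isothiourea kinetic resolution of allylic alcohols), which has not been shown with an α,β-unsaturated acyl donor or for epimer convergence on a polyfunctional macrocyclic carbinol.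

Step 16
Reactants: 28 [(1E,5Z,8R,10R)-5-({[tert-butyl(dimethyl)silyl]oxy}methyl)-10-[(3-methylbut-2-enoyl)oxy]-8-(prop-1-en-2-yl)cyclodeca-1,5-dien-1-yl]methyl (2R,3S)-3-{[tert-butyl(dimethyl)silyl]oxy}-2-methylbutanoate
Product: 29 [(1E,5Z,8R,10R)-5-(hydroxymethyl)-10-[(3-methylbut-2-enoyl)oxy]-8-(prop-1-en-2-yl)cyclodeca-1,5-dien-1-yl]methyl (2R,3S)-3-hydroxy-2-methylbutanoate
Conditions: HF·pyridine, pyridine, THF, 0 to 23 °C
Reagents that add atoms: none
Why: Buffered fluoride desilylation removes both silyl ethers without acyl migration or acid-induced transannular cyclisation of the 1,5-diene, freeing the C15 allylic alcohol needed for directed epoxidation.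

Step 17
Reactants: 29 [(1E,5Z,8R,10R)-5-(hydroxymethyl)-10-[(3-methylbut-2-enoyl)oxy]-8-(prop-1-en-2-yl)cyclodeca-1,5-dien-1-yl]methyl (2R,3S)-3-hydroxy-2-methylbutanoate
Product: 30 [(1S,4E,6R,8S,10R)-1-(hydroxymethyl)-6-[(3-methylbut-2-enoyl)oxy]-8-(prop-1-en-2-yl)-11-oxabicyclo[8.1.0]undec-4-en-5-yl]methyl (2R,3S)-3-hydroxy-2-methylbutanoate
Conditions: Ti(OiPr)4 (20 mol%), L-(+)-diethyl tartrate (24 mol%), t-BuOOH, 4 Å molecular sieves, CH2Cl2, −20 °C
Reagents that add atoms: tert-butyl hydroperoxide, CC(C)(C)OO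
Why: Sharpless asymmetric epoxidation, in which only C4=C5 carries a free allylic hydroxyl and the titanium–L-tartrate complex delivers oxygen to the face that gives the 4S,5R oxirane (the same facial sense that converts geraniol into its 2S,3S epoxide), forming both C–O bonds of the second ring.

Step 18
Reactants: 30 [(1S,4E,6R,8S,10R)-1-(hydroxymethyl)-6-[(3-methylbut-2-enoyl)oxy]-8-(prop-1-en-2-yl)-11-oxabicyclo[8.1.0]undec-4-en-5-yl]methyl (2R,3S)-3-hydroxy-2-methylbutanoate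
Product: 31 [(1S,4E,6R,8S,10R)-8-(3-chloroprop-1-en-2-yl)-1-(hydroxymethyl)-6-[(3-methylbut-2-enoyl)oxy]-11-oxabicyclo[8.1.0]undec-4-en-5-yl]methyl (2R,3S)-3-hydroxy-2-methylbutanoate
Conditions: Ca(OCl)2, CO2 (solid), CH2Cl2/H2O, 0 °C
Reagents that add atoms: calcium hypochlorite, [Ca+2].[O-]Cl.[O-]Cl
Why: Ene-type allylic chlorination by HOCl, in which the isolated 1,1-disubstituted propenyl group is the only electron-rich alkene left (C1=C10 is deactivated by two allylic acyloxy groups, the senecioate is conjugated, C4=C5 is already the oxirane) and loss of a methyl hydrogen gives the 2-(chloromethyl)vinyl unit.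

Step 19
Reactants: 31 [(1S,4E,6R,8S,10R)-8-(3-chloroprop-1-en-2-yl)-1-(hydroxymethyl)-6-[(3-methylbut-2-enoyl)oxy]-11-oxabicyclo[8.1.0]undec-4-en-5-yl]methyl (2R,3S)-3-hydroxy-2-methylbutanoate
Product: 32 [(1S,4E,6R,8S,10R)-8-[3-(acetyloxy)prop-1-en-2-yl]-1-(hydroxymethyl)-6-[(3-methylbut-2-enoyl)oxy]-11-oxabicyclo[8.1.0]undec-4-en-5-yl]methyl (2R,3S)-3-hydroxy-2-methylbutanoate
Conditions: n-Bu4NOAc, acetone, 40 °C
Reagents that add atoms: tetrabutylammonium acetate, CCCC[N+](CCCC)(CCCC)CCCC.CC([O-])=O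
Why: SN2 displacement of the primary allylic chloride by acetate (the SN2′ path gives the same product) forms the C12–O bond under nearly neutral conditions that leave the three esters and the epoxy alcohol untouched.

**Compound list**

1 | 5,6-dihydro-2H-pyran-2-one | O=C1C=CCCO1 | starting material
2 | 4,4,5,5-tetramethyl-2-(prop-1-en-2-yl)-1,3,2-dioxaborolane | CC(=C)B1OC(C)(C)C(C)(C)O1 | starting material
3 | (4R)-4-(prop-1-en-2-yl)oxan-2-one | CC(=C)[C@H]1CC(=O)OCC1 | intermediate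
4 | (3R)-5-hydroxy-N-methoxy-N-methyl-3-(prop-1-en-2-yl)pentanamide | CC(=C)[C@H](CCO)CC(=O)N(C)OC | intermediate
5 | (3R)-N-methoxy-N-methyl-5-oxo-3-(prop-1-en-2-yl)pentanamide | CC(=C)[C@H](CC=O)CC(=O)N(C)OC | intermediate
6 | tert-butyl[(2-bromoprop-2-en-1-yl)oxy]dimethylsilane | C=C(Br)CO[Si](C)(C)C(C)(C)C | starting material
7 | {3-[tert-butyl(dimethyl)silyl]oxyprop-1-en-2-yl}lithium | [Li]C(=C)CO[Si](C)(C)C(C)(C)C | intermediate
8 | (3R,5RS)-6-({[tert-butyl(dimethyl)silyl]oxy}methyl)-5-hydroxy-N-methoxy-N-methyl-3-(prop-1-en-2-yl)hept-6-enamide | CC(=C)[C@H](CC(O)C(=C)CO[Si](C)(C)C(C)(C)C)CC(=O)N(C)OC | intermediate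
9 | (3R,5RS)-6-({[tert-butyl(dimethyl)silyl]oxy}methyl)-5-(ethenyloxy)-N-methoxy-N-methyl-3-(prop-1-en-2-yl)hept-6-enamide | CC(=C)[C@H](CC(OC=C)C(=C)CO[Si](C)(C)C(C)(C)C)CC(=O)N(C)OC | intermediate
10 | (3R,5Z)-6-({[tert-butyl(dimethyl)silyl]oxy}methyl)-N-methoxy-N-methyl-9-oxo-3-(prop-1-en-2-yl)non-5-enamide | CC(=C)[C@H](C/C=C(\CO[Si](C)(C)C(C)(C)C)CCC=O)CC(=O)N(C)OC | intermediate
11 | methyl 2-[bis(2,2,2-trifluoroethoxy)phosphoryl]acetate | COC(=O)CP(=O)(OCC(F)(F)F)OCC(F)(F)F | starting material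
12 | methyl 2-[bis(2,2,2-trifluoroethoxy)phosphoryl]-2,2-dibromoacetate | COC(=O)C(Br)(Br)P(=O)(OCC(F)(F)F)OCC(F)(F)F | intermediate
13 | methyl 2-[bis(2,2,2-trifluoroethoxy)phosphoryl]-2-bromoacetate (racemic) | COC(=O)C(Br)P(=O)(OCC(F)(F)F)OCC(F)(F)F | intermediate
14 | methyl (2E,6Z,9R)-2-bromo-6-({[tert-butyl(dimethyl)silyl]oxy}methyl)-11-[methoxy(methyl)amino]-11-oxo-9-(prop-1-en-2-yl)undeca-2,6-dienoate | CC(=C)[C@H](C/C=C(\CO[Si](C)(C)C(C)(C)C)CC/C=C(/Br)C(=O)OC)CC(=O)N(C)OC | intermediate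
15 | (3R,5Z,9E)-10-bromo-6-({[tert-butyl(dimethyl)silyl]oxy}methyl)-11-hydroxy-3-(prop-1-en-2-yl)undeca-5,9-dienal | CC(=C)[C@H](C/C=C(\CO[Si](C)(C)C(C)(C)C)CC/C=C(/Br)CO)CC=O | intermediate
16 | (1RS,2E,6Z,9R)-6-({[tert-butyl(dimethyl)silyl]oxy}methyl)-2-(hydroxymethyl)-9-(prop-1-en-2-yl)cyclodeca-2,6-dien-1-ol | CC(=C)[C@H]1CC(O)/C(CO)=C/CC/C(CO[Si](C)(C)C(C)(C)C)=C/C1 | intermediate
17 | (4R)-4-benzyl-3-propanoyl-1,3-oxazolidin-2-one | CCC(=O)N1[C@H](Cc2ccccc2)COC1=O | starting material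
18 | acetaldehyde | CC=O | starting material
19 | (4R)-4-benzyl-3-[(1Z)-1-[(dibutylboranyl)oxy]prop-1-en-1-yl]-1,3-oxazolidin-2-one | C/C=C(\OB(CCCC)CCCC)N1[C@H](Cc2ccccc2)COC1=O | intermediate
20 | (4R)-4-benzyl-3-[(2R,3S)-3-[(dibutylboranyl)oxy]-2-methylbutanoyl]-1,3-oxazolidin-2-one | O=C([C@H](C)[C@H](C)OB(CCCC)CCCC)N1[C@H](Cc2ccccc2)COC1=O | intermediate
21 | (4R)-4-benzyl-3-[(2R,3S)-3-hydroxy-2-methylbutanoyl]-1,3-oxazolidin-2-one | O=C([C@H](C)[C@H](C)O)N1[C@H](Cc2ccccc2)COC1=O | intermediate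
22 | (4R)-4-benzyl-3-[(2R,3S)-3-{[tert-butyl(dimethyl)silyl]oxy}-2-methylbutanoyl]-1,3-oxazolidin-2-one | O=C([C@H](C)[C@H](C)O[Si](C)(C)C(C)(C)C)N1[C@H](Cc2ccccc2)COC1=O | intermediate
23 | (2R,3S)-3-{[tert-butyl(dimethyl)silyl]oxy}-2-methylbutaneperoxoic acid | OOC(=O)[C@H](C)[C@H](C)O[Si](C)(C)C(C)(C)C | intermediate
24 | (2R,3S)-3-{[tert-butyl(dimethyl)silyl]oxy}-2-methylbutanoic acid | OC(=O)[C@H](C)[C@H](C)O[Si](C)(C)C(C)(C)C | intermediate
25 | [(1E,5Z,8R,10RS)-5-({[tert-butyl(dimethyl)silyl]oxy}methyl)-10-hydroxy-8-(prop-1-en-2-yl)cyclodeca-1,5-dien-1-yl]methyl (2R,3S)-3-{[tert-butyl(dimethyl)silyl]oxy}-2-methylbutanoate | CC(=C)[C@H]1CC(O)/C(COC(=O)[C@H](C)[C@H](C)O[Si](C)(C)C(C)(C)C)=C/CC/C(CO[Si](C)(C)C(C)(C)C)=C/C1 | intermediate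
26 | 3-methylbut-2-enoic acid | CC(C)=CC(O)=O | starting material
27 | 3-methylbut-2-enoic propan-2-yl carbonic anhydride | CC(C)=CC(=O)OC(=O)OC(C)C | intermediate
28 | [(1E,5Z,8R,10R)-5-({[tert-butyl(dimethyl)silyl]oxy}methyl)-10-[(3-methylbut-2-enoyl)oxy]-8-(prop-1-en-2-yl)cyclodeca-1,5-dien-1-yl]methyl (2R,3S)-3-{[tert-butyl(dimethyl)silyl]oxy}-2-methylbutanoate | CC(=C)[C@H]1C[C@@H](OC(=O)C=C(C)C)/C(COC(=O)[C@H](C)[C@H](C)O[Si](C)(C)C(C)(C)C)=C/CC/C(CO[Si](C)(C)C(C)(C)C)=C/C1 | intermediate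
29 | [(1E,5Z,8R,10R)-5-(hydroxymethyl)-10-[(3-methylbut-2-enoyl)oxy]-8-(prop-1-en-2-yl)cyclodeca-1,5-dien-1-yl]methyl (2R,3S)-3-hydroxy-2-methylbutanoate | CC(=C)[C@H]1C[C@@H](OC(=O)C=C(C)C)/C(COC(=O)[C@H](C)[C@H](C)O)=C/CC/C(CO)=C/C1 | intermediate
30 | [(1S,4E,6R,8S,10R)-1-(hydroxymethyl)-6-[(3-methylbut-2-enoyl)oxy]-8-(prop-1-en-2-yl)-11-oxabicyclo[8.1.0]undec-4-en-5-yl]methyl (2R,3S)-3-hydroxy-2-methylbutanoate | CC(=C)[C@H]1C[C@@H](OC(=O)C=C(C)C)/C(COC(=O)[C@H](C)[C@H](C)O)=C/CC[C@@]2(CO)O[C@@H]2C1 | intermediate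
31 | [(1S,4E,6R,8S,10R)-8-(3-chloroprop-1-en-2-yl)-1-(hydroxymethyl)-6-[(3-methylbut-2-enoyl)oxy]-11-oxabicyclo[8.1.0]undec-4-en-5-yl]methyl (2R,3S)-3-hydroxy-2-methylbutanoate | C=C(CCl)[C@H]1C[C@@H](OC(=O)C=C(C)C)/C(COC(=O)[C@H](C)[C@H](C)O)=C/CC[C@@]2(CO)O[C@@H]2C1 | intermediate
32 | [(1S,4E,6R,8S,10R)-8-[3-(acetyloxy)prop-1-en-2-yl]-1-(hydroxymethyl)-6-[(3-methylbut-2-enoyl)oxy]-11-oxabicyclo[8.1.0]undec-4-en-5-yl]methyl (2R,3S)-3-hydroxy-2-methylbutanoate (CNP0227102.1) | C=C(COC(C)=O)[C@H]1C[C@@H](OC(=O)C=C(C)C)/C(COC(=O)[C@H](C)[C@H](C)O)=C/CC[C@@]2(CO)O[C@@H]2C1 | target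

**Step count and risks**

Total step count: 19. Longest linear sequence: 14 steps (1–5, 8–10, 14–19).

Three steps most likely to fail:

Step 15 (the proposed new stereoconvergent acylation). The ruthenium catalyst may be poisoned by the acyl donor, the macrocyclic carbinol may epimerise too slowly, or the isothiourea may select poorly. The fallback uses known chemistry, sets out from 25 and comes back at 28. Dess–Martin oxidation (NaHCO3, CH2Cl2) of the epimer mixture gives the cyclodecadienone ester [(1E,5Z,8R)-5-({[tert-butyl(dimethyl)silyl]oxy}methyl)-10-oxo-8-(prop-1-en-2-yl)cyclodeca-1,5-dien-1-yl]methyl (2R,3S)-3-{[tert-butyl(dimethyl)silyl]oxy}-2-methylbutanoate F1. Corey–Bakshi–Shibata reduction with (S)-2-methyl-CBS-oxazaborolidine and catecholborane (PhMe, −78 °C; the alkenyl side acts as the large group) gives the single 10R carbinol [(1E,5Z,8R,10R)-5-({[tert-butyl(dimethyl)silyl]oxy}methyl)-10-hydroxy-8-(prop-1-en-2-yl)cyclodeca-1,5-dien-1-yl]methyl (2R,3S)-3-{[tert-butyl(dimethyl)silyl]oxy}-2-methylbutanoate F2. Acylation with 3-methylbut-2-enoyl chloride and pyridine (CH2Cl2, 0 °C, no DMAP so the enoate does not deconjugate) then gives 28.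

Step 10 (ten-membered ring closure with an unactivated alkenyl bromide). The fallback sets out from 15 and comes back at 16, replacing chromium/nickel insertion by boron-to-rhodium transmetalation. Miyaura borylation (B2pin2, Pd(dppf)Cl2, KOAc, dioxane, 80 °C) gives the alkenyl boronate (3R,5Z,9Z)-6-({[tert-butyl(dimethyl)silyl]oxy}methyl)-11-hydroxy-3-(prop-1-en-2-yl)-10-(4,4,5,5-tetramethyl-1,3,2-dioxaborolan-2-yl)undeca-5,9-dienal F3. Rhodium-catalysed intramolecular 1,2-addition to the aldehyde ([Rh(cod)OH]2, dioxane/H2O, 40 °C, 2 mM) then closes the ring to 16.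

Step 17 (directed epoxidation of a hindered 2,3-disubstituted allylic alcohol inside a chiral macrocycle, where reagent and ring facial bias may be mismatched). The fallback sets out from 28 and comes back at 30, switching from hydroxyl-directed to non-directed catalyst-controlled epoxidation. Shi epoxidation (fructose-derived ketone catalyst of the enantiomeric series that attacks the required face, KHSO5 as its triple salt 2KHSO5·KHSO4·K2SO4, K2CO3, MeCN/dimethoxymethane/buffer, 0 °C) of the most electron-rich alkene (C4=C5) gives the epoxide [(1S,4E,6R,8S,10R)-1-({[tert-butyl(dimethyl)silyl]oxy}methyl)-6-[(3-methylbut-2-enoyl)oxy]-8-(prop-1-en-2-yl)-11-oxabicyclo[8.1.0]undec-4-en-5-yl]methyl (2R,3S)-3-{[tert-butyl(dimethyl)silyl]oxy}-2-methylbutanoate F4. HF·pyridine (pyridine, THF) then removes both silyl groups to give 30.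

Further compounds

F1 | step 15 | [(1E,5Z,8R)-5-({[tert-butyl(dimethyl)silyl]oxy}methyl)-10-oxo-8-(prop-1-en-2-yl)cyclodeca-1,5-dien-1-yl]methyl (2R,3S)-3-{[tert-butyl(dimethyl)silyl]oxy}-2-methylbutanoate | CC(=C)[C@H]1CC(=O)/C(COC(=O)[C@H](C)[C@H](C)O[Si](C)(C)C(C)(C)C)=C/CC/C(CO[Si](C)(C)C(C)(C)C)=C/C1
F2 | step 15 | [(1E,5Z,8R,10R)-5-({[tert-butyl(dimethyl)silyl]oxy}methyl)-10-hydroxy-8-(prop-1-en-2-yl)cyclodeca-1,5-dien-1-yl]methyl (2R,3S)-3-{[tert-butyl(dimethyl)silyl]oxy}-2-methylbutanoate | CC(=C)[C@H]1C[C@@H](O)/C(COC(=O)[C@H](C)[C@H](C)O[Si](C)(C)C(C)(C)C)=C/CC/C(CO[Si](C)(C)C(C)(C)C)=C/C1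
F3 | step 10 | (3R,5Z,9Z)-6-({[tert-butyl(dimethyl)silyl]oxy}methyl)-11-hydroxy-3-(prop-1-en-2-yl)-10-(4,4,5,5-tetramethyl-1,3,2-dioxaborolan-2-yl)undeca-5,9-dienal | CC(=C)[C@H](C/C=C(\CO[Si](C)(C)C(C)(C)C)CC/C=C(/B1OC(C)(C)C(C)(C)O1)CO)CC=O
F4 | step 17 | [(1S,4E,6R,8S,10R)-1-({[tert-butyl(dimethyl)silyl]oxy}methyl)-6-[(3-methylbut-2-enoyl)oxy]-8-(prop-1-en-2-yl)-11-oxabicyclo[8.1.0]undec-4-en-5-yl]methyl (2R,3S)-3-{[tert-butyl(dimethyl)silyl]oxy}-2-methylbutanoate | CC(=C)[C@H]1C[C@@H](OC(=O)C=C(C)C)/C(COC(=O)[C@H](C)[C@H](C)O[Si](C)(C)C(C)(C)C)=C/CC[C@@]2(CO[Si](C)(C)C(C)(C)C)O[C@@H]2C1
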